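**Plan**
- Retrosynthesis: the acid comes from its methyl ester. The 3,6-dihydro-1,2-dioxine is cut at C3–C4 and, in the same operation, at O2–C3. This gives an acyclic tertiary silyl peroxide (C4–C14) and methyl 3,3-dimethoxypropanoate (C1–C3).
- C6–O1 is cut back to a trisubstituted oxirane plus H2O2. C5–C6 and C6–C7 are cut to but-1-yne, (R)-2-chloropropanoic acid and a C7–C14 bromide. The bromide comes from hex-1-ene, Et3Al, vinyl bromide and Me3Al.
- Enabling feature: C3 bears one H and O2 of the O1–O2 bond, so it is a latent peroxycarbenium ion. It lies 1,6 (C3–O2–O1–C6–C5=C4) to C4 of the only ring alkene. A silyl group on C4, cis to C6, makes C4 the nucleophile, and its loss puts C4=C5 back where the dioxine ring has it.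
- Forward order: side chain, then α-chloroketone, alkynyl carbinol, (Z)-vinylsilane, helper oxirane ring, tertiary hydroperoxide and silyl peroxide. The helper carbinol carbon is then turned into the C6 ethyl group. The only ring of the target closes in the penultimate step, followed by saponification.
- Stereochemistry: C10 and C8 come from catalyst control (two asymmetric carboaluminations). C6 is relayed from the bought stereocentre of (R)-2-chloropropanoic acid (Cornforth-controlled addition, then inversion by H2O2), and that bought centre is then erased. C3 is set from C6 in the ring closure.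

Key step: step 13

Remarks on the chemistry
- Locants: C1 is the carboxyl carbon. C3 (bound to O2) and C6 (bound to O1) are the ring sp3 carbons, and C4=C5 is the ring alkene. C7–C14 is the side chain (methyl on C8, ethyl on C10). C1′–C2′ is the ethyl group on C6.
- Assumption: (+)-(NMI)2ZrCl2 is taken to add the alkyl group to the face of a simple 1-alkene that gives the (S)-2-alkylalkylaluminium compounds; the (−)-catalyst gives the R series.

Step 1
Reactants: 1 hex-1-ene; 2 triethylaluminium; 3 bromoethene (vinyl bromide)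
Product: 5 (4S)-4-ethyloct-1-ene, via alkylalane 4 (not isolated)
Conditions: 2, (+)-(NMI)2ZrCl2 (NMI = 1-neomenthylindenyl, 5 mol %), CH2Cl2, 0 → 23 °C; evaporate; Zn(OTf)2, DMF, 70 °C; 3, Pd(DPEphos)Cl2 (3 mol %), i-Bu2AlH (6 mol %), DMF, 23 °C; aq HCl
Reagents that add atoms: none
Why: Zirconium-catalysed asymmetric carboalumination (ZACA) adds Et–Al across the terminal alkene with ethyl going to C10 on the face chosen by the chiral zirconocene, and the primary alkylalane, after transfer to zinc, undergoes a Negishi-type Pd-catalysed coupling with vinyl bromide that does not touch the new stereocentre.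

Step 2
Reactants: 5 (4S)-4-ethyloct-1-ene; 6 trimethylaluminium
Product: 8 (2S,4S)-4-ethyl-2-methyloctan-1-ol, via alkylalane 7 (not isolated)
Conditions: 6, (+)-(NMI)2ZrCl2 (5 mol %), CH2Cl2, 23 °C; then O2 (1 atm), 0 °C; aq HCl; chromatography
Reagents that add atoms: dioxygen O=O
Why: A second ZACA reaction (methylalumination) sets C8 under catalyst control, the C–Al bond is oxidised by O2 to the primary alcohol, and at the alcohol stage the minor diastereomer should be removable by chromatography.

Step 3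
Reactants: 8 (2S,4S)-4-ethyl-2-methyloctan-1-ol
Product: 9 (2S,4S)-1-bromo-4-ethyl-2-methyloctane
Conditions: CBr4, PPh3, CH2Cl2, 0 °C
Reagents that add atoms: carbon tetrabromide BrC(Br)(Br)Br
Why: The Appel reaction converts a primary alcohol into the bromide by SN2 displacement at C7, one carbon away from the nearest stereocentre.

Step 4
Reactants: 10 (2R)-2-chloropropanoic acid
Product: 11 (2R)-2-chloro-N-methoxy-N-methylpropanamide
Conditions: MeONHMe·HCl, EDC, N-methylmorpholine, CH2Cl2, 0 °C
Reagents that add atoms: N,O-dimethylhydroxylamine hydrochloride CNOC.Cl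
Why: Carbodiimide amide coupling at 0 °C with a weak base gives the Weinreb amide without passing through a ketene, so the bought stereocentre should be kept.

Step 5
Reactants: 9 (2S,4S)-1-bromo-4-ethyl-2-methyloctane; 11 (2R)-2-chloro-N-methoxy-N-methylpropanamide
Product: 13 (2R,5S,7S)-2-chloro-7-ethyl-5-methylundecan-3-one, via Grignard reagent 12 (not isolated)
Conditions: Mg, Et2O, reflux; then 11, THF, −20 °C; cold 1 M HCl
Reagents that add atoms: none
Why: In the Weinreb ketone synthesis the chelated tetrahedral adduct survives until the quench, so a single addition forms the C6–C7 bond and the low temperature limits enolisation of the α-chloro carbonyl unit.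

Step 6
Reactants: 13 (2R,5S,7S)-2-chloro-7-ethyl-5-methylundecan-3-one; 14 but-1-yne
Product: 16 (2R,3S)-2-chloro-3-[(2S,4S)-4-ethyl-2-methyloctyl]hept-4-yn-3-ol, via lithium butynide 15 (not isolated)
Conditions: 14, n-BuLi, THF, −78 °C; then 13, −78 °C; aq NH4Cl at −78 °C; chromatography
Reagents that add atoms: none
Why: The 1,2-addition follows the Cornforth model (the polar Felkin–Anh model predicts the same sense), with C–Cl anti to C=O and the acetylide passing the hydrogen of the chlorinated carbon, so the bought centre fixes C6, and the minor C6 epimer is a diastereomer that chromatography can remove.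

Step 7
Reactants: 16 (2R,3S)-2-chloro-3-[(2S,4S)-4-ethyl-2-methyloctyl]hept-4-yn-3-ol
Product: 17 (2R,3S,4Z)-2-chloro-3-[(2S,4S)-4-ethyl-2-methyloctyl]-5-(triethylsilyl)hept-4-en-3-ol
Conditions: Et3SiH, [Cp*Ru(MeCN)3]PF6 (3 mol %), CH2Cl2, 0 → 23 °C
Reagents that add atoms: triethylsilane CC[SiH](CC)CC
Why: Ruthenium-catalysed trans-hydrosilylation of an internal propargylic alcohol places silicon on the alkyne carbon distal to the carbinol (C4) and hydrogen on C5 from the opposite side, which gives the geometry with Si cis to C6 that the ring closure needs.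

Step 8
Reactants: 17 (2R,3S,4Z)-2-chloro-3-[(2S,4S)-4-ethyl-2-methyloctyl]-5-(triethylsilyl)hept-4-en-3-ol
Product: 18 (2S,3S)-2-[(2S,4S)-4-ethyl-2-methyloctyl]-3-methyl-2-[(1Z)-2-(triethylsilyl)but-1-en-1-yl]oxirane
Conditions: NaH, THF, 0 °C
Reagents that add atoms: none
Why: An intramolecular Williamson (3-exo-tet) displacement of chloride by the tertiary alkoxide closes the helper oxirane with retention at C6 and inversion at C1′.

Step 9
Reactants: 18 (2S,3S)-2-[(2S,4S)-4-ethyl-2-methyloctyl]-3-methyl-2-[(1Z)-2-(triethylsilyl)but-1-en-1-yl]oxirane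
Product: 19 (2S,3R,4Z)-3-[(2S,4S)-4-ethyl-2-methyloctyl]-3-hydroperoxy-5-(triethylsilyl)hept-4-en-2-ol
Conditions: anhydrous H2O2 in Et2O, H3PMo12O40 (3 mol %), 0 → 23 °C
Reagents that add atoms: hydrogen peroxide OO
Why: Acid-catalysed perhydrolysis of a trisubstituted epoxide opens the more substituted C6–O bond in a borderline SN2 process with inversion, so O1 arrives on the face opposite the oxirane oxygen, and A(1,3) strain from the cis silyl group keeps the C4=C5 π bond out of conjugation and so disfavours a free allyl cation.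

Step 10
Reactants: 19 (2S,3R,4Z)-3-[(2S,4S)-4-ethyl-2-methyloctyl]-3-hydroperoxy-5-(triethylsilyl)hept-4-en-2-ol
Product: 20 (2S,3R,4Z)-3-[(2S,4S)-4-ethyl-2-methyloctyl]-5-(triethylsilyl)-3-[(triethylsilyl)peroxy]hept-4-en-2-ol
Conditions: Et3SiCl (1.05 equiv), imidazole, CH2Cl2, −40 °C
Reagents that add atoms: chlorotriethylsilane CC[Si](Cl)(CC)CC
Why: The hydroperoxide O–H is more acidic and, through the α-effect, more nucleophilic than the hindered secondary alcohol next to the quaternary carbon, so one equivalent of silyl chloride should silylate the peroxide oxygen selectively.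

Step 11
Reactants: 20 (2S,3R,4Z)-3-[(2S,4S)-4-ethyl-2-methyloctyl]-5-(triethylsilyl)-3-[(triethylsilyl)peroxy]hept-4-en-2-ol
Product: 21 (3S,4Z)-3-[(2S,4S)-4-ethyl-2-methyloctyl]-5-(triethylsilyl)-3-[(triethylsilyl)peroxy]hepta-1,4-diene
Conditions: Martin sulfurane Ph2S[OC(CF3)2Ph]2, CH2Cl2, 0 → 23 °C
Reagents that add atoms: none
Why: Dehydration with Martin sulfurane goes through an alkoxysulfurane that loses a methyl hydrogen in an E2-type step (these are the only β-hydrogens, since C6 is quaternary), which erases the helper stereocentre and gives the vinyl group without a free cation.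

Step 12
Reactants: 21 (3S,4Z)-3-[(2S,4S)-4-ethyl-2-methyloctyl]-5-(triethylsilyl)-3-[(triethylsilyl)peroxy]hepta-1,4-diene
Product: 22 (3Z,5R)-5-[(2S,4S)-4-ethyl-2-methyloctyl]-3-(triethylsilyl)-5-[(triethylsilyl)peroxy]hept-3-ene
Conditions: 2-nitrobenzenesulfonohydrazide, Et3N, CH2Cl2, 23 °C
Reagents that add atoms: none
Why: Diimide reduction is a concerted syn transfer of H2 that is far faster for the monosubstituted vinyl group than for the hindered trisubstituted vinylsilane and leaves O–O bonds untouched, so the vinyl group becomes the C6 ethyl group.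

Step 13
Reactants: 22 (3Z,5R)-5-[(2S,4S)-4-ethyl-2-methyloctyl]-3-(triethylsilyl)-5-[(triethylsilyl)peroxy]hept-3-ene; 23 methyl 3,3-dimethoxypropanoate
Product: 26 methyl 2-[(3R,6R)-4,6-diethyl-6-[(2S,4S)-4-ethyl-2-methyloctyl]-3,6-dihydro-1,2-dioxin-3-yl]acetate, via mixed peroxyacetal 24 (not isolated), via peroxycarbenium triflate 25 (not isolated)
Conditions: 23 (1.5 equiv), Me3SiOTf (0.3 equiv), 2,6-di-tert-butyl-4-methylpyridine (0.1 equiv), 4 Å MS, CH2Cl2, −78 → −30 °C
Reagents that add atoms: none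
Why: Proposed new method: Me3SiOTf first swaps one methoxy group of 23 for the peroxide oxygen of 22 (silyl-triflate-catalysed transacetalisation, giving 24) and then ionises the remaining C3–OMe bond to the peroxycarbenium ion 25; C4 of the (Z)-vinylsilane attacks C3, the C5 cation so formed is held by the β C4–Si bond, and loss of the silyl group (which regenerates silyl triflate) restores C4=C5 exactly where the ring has it. The closest known reaction types are the capture of peroxycarbenium ions by allylsilanes, silyl enol ethers and alkenes (routes to 1,2-dioxanes and 1,2-dioxolanes) and the vinylsilane-terminated (silyl-Prins) cyclisation of oxocarbenium ions to 5,6-dihydro-2H-pyrans; new here is their union, the ipso-substitution of a vinylsilane by a peroxycarbenium ion. The one ring formed, the 3,6-dihydro-1,2-dioxine, closes in a 6-endo-trig mode (C4 and C5 both end up in the ring, as does the O2=C3 bond of the cation), and the Z geometry with Si cis to C6 is what lets C3 reach C4. C3 is set by C6 through a chair-like transition state in which the E-configured cation holds CH2CO2Me pseudoequatorial, the β-branched C7 chain on C6 is pseudoequatorial and the smaller ethyl group takes the pseudoaxial site that lies 1,3 to the departing silyl group, which places CH2CO2Me cis to ethyl and so gives (3R) from (6R). The step needs ionisation of C–OMe rather than O–O or C6–O heterolysis, which low temperature, a silyl triflate in place of TiCl4 or SnCl4 and the A(1,3)-twisted alkene should favour, and it needs attack through C4 rather than C5 (which would give a five-membered peroxide), which the β-silicon effect secures. No 2-oxonia-Cope escape exists, because it would have to break O1–C6 and create an O=O cation, so C6 is not scrambled.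

Step 14
Reactants: 26 methyl 2-[(3R,6R)-4,6-diethyl-6-[(2S,4S)-4-ethyl-2-methyloctyl]-3,6-dihydro-1,2-dioxin-3-yl]acetate
Product: 27 2-[(3R,6R)-4,6-diethyl-6-[(2S,4S)-4-ethyl-2-methyloctyl]-3,6-dihydro-1,2-dioxin-3-yl]acetic acid (CNP0179105.1)
Conditions: LiOH, THF–H2O (3:1), 0 → 23 °C; then 1 M HCl to pH 3
Reagents that add atoms: lithium hydroxide [Li+].[OH-]
Why: Saponification of the methyl ester with LiOH at or below room temperature is tolerated by dialkyl peroxides of this ring type and touches no stereocentre.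

**Compound list**
1 | hex-1-ene | C=CCCCC | starting material
2 | triethylaluminium | CC[Al](CC)CC | starting material
3 | bromoethene (vinyl bromide) | C=CBr | starting material
4 | diethyl[(2S)-2-ethylhexyl]aluminium | CCCC[C@H](CC)C[Al](CC)CC | intermediate
5 | (4S)-4-ethyloct-1-ene | CCCC[C@H](CC)CC=C | intermediate
6 | trimethylaluminium | C[Al](C)C | starting material
7 | [(2S,4S)-4-ethyl-2-methyloctyl]dimethylaluminium | CCCC[C@H](CC)C[C@H](C)C[Al](C)C | intermediate
8 | (2S,4S)-4-ethyl-2-methyloctan-1-ol | CCCC[C@H](CC)C[C@H](C)CO | intermediate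
9 | (2S,4S)-1-bromo-4-ethyl-2-methyloctane | CCCC[C@H](CC)C[C@H](C)CBr | intermediate
10 | (2R)-2-chloropropanoic acid | C[C@@H](Cl)C(=O)O | starting material
11 | (2R)-2-chloro-N-methoxy-N-methylpropanamide | C[C@@H](Cl)C(=O)N(C)OC | intermediate
12 | [(2S,4S)-4-ethyl-2-methyloctyl]magnesium bromide | CCCC[C@H](CC)C[C@H](C)C[Mg]Br | intermediate
13 | (2R,5S,7S)-2-chloro-7-ethyl-5-methylundecan-3-one | CCCC[C@H](CC)C[C@H](C)CC(=O)[C@H](Cl)C | intermediate
14 | but-1-yne | C#CCC | starting material
15 | but-1-yn-1-yllithium | [Li]C#CCC | intermediate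
16 | (2R,3S)-2-chloro-3-[(2S,4S)-4-ethyl-2-methyloctyl]hept-4-yn-3-ol | CCCC[C@H](CC)C[C@H](C)C[C@@](O)([C@H](Cl)C)C#CCC | intermediate
17 | (2R,3S,4Z)-2-chloro-3-[(2S,4S)-4-ethyl-2-methyloctyl]-5-(triethylsilyl)hept-4-en-3-ol | CCCC[C@H](CC)C[C@H](C)C[C@@](O)([C@H](Cl)C)/C=C(/CC)[Si](CC)(CC)CC | intermediate
18 | (2S,3S)-2-[(2S,4S)-4-ethyl-2-methyloctyl]-3-methyl-2-[(1Z)-2-(triethylsilyl)but-1-en-1-yl]oxirane | CCCC[C@H](CC)C[C@H](C)C[C@@]1(/C=C(/CC)[Si](CC)(CC)CC)O[C@H]1C | intermediate
19 | (2S,3R,4Z)-3-[(2S,4S)-4-ethyl-2-methyloctyl]-3-hydroperoxy-5-(triethylsilyl)hept-4-en-2-ol | CCCC[C@H](CC)C[C@H](C)C[C@](OO)([C@@H](O)C)/C=C(/CC)[Si](CC)(CC)CC | intermediate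
20 | (2S,3R,4Z)-3-[(2S,4S)-4-ethyl-2-methyloctyl]-5-(triethylsilyl)-3-[(triethylsilyl)peroxy]hept-4-en-2-ol | CCCC[C@H](CC)C[C@H](C)C[C@](OO[Si](CC)(CC)CC)([C@@H](O)C)/C=C(/CC)[Si](CC)(CC)CC | intermediate
21 | (3S,4Z)-3-[(2S,4S)-4-ethyl-2-methyloctyl]-5-(triethylsilyl)-3-[(triethylsilyl)peroxy]hepta-1,4-diene | CCCC[C@H](CC)C[C@H](C)C[C@](OO[Si](CC)(CC)CC)(C=C)/C=C(/CC)[Si](CC)(CC)CC | intermediate
22 | (3Z,5R)-5-[(2S,4S)-4-ethyl-2-methyloctyl]-3-(triethylsilyl)-5-[(triethylsilyl)peroxy]hept-3-ene | CCCC[C@H](CC)C[C@H](C)C[C@](OO[Si](CC)(CC)CC)(CC)/C=C(/CC)[Si](CC)(CC)CC | intermediate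
23 | methyl 3,3-dimethoxypropanoate | COC(OC)CC(=O)OC | starting material
24 | methyl 3-methoxy-3-{[(3Z,5R)-5-[(2S,4S)-4-ethyl-2-methyloctyl]-3-(triethylsilyl)hept-3-en-5-yl]peroxy}propanoate (both epimers at the acetal carbon) | CCCC[C@H](CC)C[C@H](C)C[C@](OOC(OC)CC(=O)OC)(CC)/C=C(/CC)[Si](CC)(CC)CC | intermediate
25 | peroxycarbenium triflate derived from 24 by loss of methoxide (C3=O2 cation) | CCCC[C@H](CC)C[C@H](C)C[C@](O[O+]=CCC(=O)OC)(CC)/C=C(/CC)[Si](CC)(CC)CC.[O-]S(=O)(=O)C(F)(F)F | intermediate
26 | methyl 2-[(3R,6R)-4,6-diethyl-6-[(2S,4S)-4-ethyl-2-methyloctyl]-3,6-dihydro-1,2-dioxin-3-yl]acetate | CCCC[C@H](CC)C[C@H](C)C[C@]1(CC)C=C(CC)[C@@H](CC(=O)OC)OO1 | intermediate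
27 | 2-[(3R,6R)-4,6-diethyl-6-[(2S,4S)-4-ethyl-2-methyloctyl]-3,6-dihydro-1,2-dioxin-3-yl]acetic acid | CCCC[C@H](CC)C[C@H](C)C[C@]1(CC)C=C(CC)[C@@H](CC(=O)O)OO1 | target

**Step count**
Total step count: 14. Longest linear sequence: 13 steps (steps 1–3 and 5–14).

**Steps most likely to fail**

**Step 13.**
- What may go wrong: proton loss from the cation instead of ring closure; heterolysis of the O–O bond with migration of the alkenyl group; protodesilylation; or poor facial selectivity at C3.
- The fallback uses known chemistry, sets out from 22 and closes the ring at O2–C3 instead.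
- Iododesilylation with N-iodosuccinimide in MeCN (retention of geometry) would give (3Z,5R)-5-[(2S,4S)-4-ethyl-2-methyloctyl]-3-iodo-5-[(triethylsilyl)peroxy]hept-3-ene F1.
- A Heck reaction with methyl acrylate (Pd(OAc)2, Ag2CO3, DMF, 40 °C) would give methyl (2E,4Z,6R,8S,10S)-4,6,10-triethyl-8-methyl-6-[(triethylsilyl)peroxy]tetradeca-2,4-dienoate F2.
- Removal of the O-silyl group (HF·pyridine, THF, 0 °C) would give methyl (2E,4Z,6R,8S,10S)-4,6,10-triethyl-6-hydroperoxy-8-methyltetradeca-2,4-dienoate F3.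
- A base-mediated 6-exo-trig intramolecular oxa-Michael addition of the hydroperoxide to C3 (catalytic Et2NH, CF3CH2OH, 23 °C) comes back to the route at 26. This addition is reversible, so C3 would be set thermodynamically.

**Step 9.**
- What may go wrong: partial ionisation towards an allyl cation with erosion of configuration at C6; attack in the SN2′ sense; acid-induced cleavage of the allylic hydroperoxide; or epoxidation of the vinylsilane.
- The fallback sets out from 16 and introduces the peroxide before the alkene exists. C6 is then propargylic, less prone to ionise and less shielded.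
- NaH in THF would give (2S,3S)-2-(but-1-yn-1-yl)-2-[(2S,4S)-4-ethyl-2-methyloctyl]-3-methyloxirane F4.
- Perhydrolysis (H2O2 in Et2O, H3PMo12O40) would give (2S,3R)-3-[(2S,4S)-4-ethyl-2-methyloctyl]-3-hydroperoxyhept-4-yn-2-ol F5.
- Selective O-silylation (Et3SiCl, imidazole) would give (2S,3R)-3-[(2S,4S)-4-ethyl-2-methyloctyl]-3-[(triethylsilyl)peroxy]hept-4-yn-2-ol F6.
- Trans-hydrosilylation (Et3SiH, [Cp*Ru(MeCN)3]PF6) comes back to the route at 20.

**Step 6.**
- What may go wrong: poor facial selectivity of the acetylide addition, or enolisation with racemisation of the α-chloroketone.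
- The fallback sets out from Grignard reagent 12 and replaces substrate control by catalyst control.
- CuI-catalysed anti-carbomagnesiation of but-2-yn-1-ol (Et2O, 0 → 23 °C) would give (2E)-2-[(2S,4S)-4-ethyl-2-methyloctyl]but-2-en-1-ol F7.
- Sharpless asymmetric epoxidation (Ti(OiPr)4, L-(+)-diethyl tartrate, t-BuOOH, 4 Å MS, CH2Cl2, −20 °C) would give [(2S,3S)-2-[(2S,4S)-4-ethyl-2-methyloctyl]-3-methyloxiran-2-yl]methanol F8.
- Dess–Martin oxidation would give (2R,3S)-2-[(2S,4S)-4-ethyl-2-methyloctyl]-3-methyloxirane-2-carbaldehyde F9.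
- A Stork–Zhao-type olefination with the α-iodo ylide made from [Ph3PCH2CH2CH3]Br (n-BuLi; I2; NaN(SiMe3)2; THF, −78 °C) would give (2S,3S)-2-[(2S,4S)-4-ethyl-2-methyloctyl]-2-[(1Z)-2-iodobut-1-en-1-yl]-3-methyloxirane F10.
- Iodine–lithium exchange (t-BuLi, Et2O, −78 °C) with an Et3SiCl quench comes back to the route at 18.

**Further compounds**
F1 | step 13 | (3Z,5R)-5-[(2S,4S)-4-ethyl-2-methyloctyl]-3-iodo-5-[(triethylsilyl)peroxy]hept-3-ene | CCCC[C@H](CC)C[C@H](C)C[C@](OO[Si](CC)(CC)CC)(CC)/C=C(/CC)I
F2 | step 13 | methyl (2E,4Z,6R,8S,10S)-4,6,10-triethyl-8-methyl-6-[(triethylsilyl)peroxy]tetradeca-2,4-dienoate | CCCC[C@H](CC)C[C@H](C)C[C@](OO[Si](CC)(CC)CC)(CC)/C=C(/CC)\C=C\C(=O)OC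
F3 | step 13 | methyl (2E,4Z,6R,8S,10S)-4,6,10-triethyl-6-hydroperoxy-8-methyltetradeca-2,4-dienoate | CCCC[C@H](CC)C[C@H](C)C[C@](OO)(CC)/C=C(/CC)\C=C\C(=O)OC
F4 | step 9 | (2S,3S)-2-(but-1-yn-1-yl)-2-[(2S,4S)-4-ethyl-2-methyloctyl]-3-methyloxirane | CCCC[C@H](CC)C[C@H](C)C[C@@]1(C#CCC)O[C@H]1C
F5 | step 9 | (2S,3R)-3-[(2S,4S)-4-ethyl-2-methyloctyl]-3-hydroperoxyhept-4-yn-2-ol | CCCC[C@H](CC)C[C@H](C)C[C@](OO)([C@@H](O)C)C#CCC
F6 | step 9 | (2S,3R)-3-[(2S,4S)-4-ethyl-2-methyloctyl]-3-[(triethylsilyl)peroxy]hept-4-yn-2-ol | CCCC[C@H](CC)C[C@H](C)C[C@](OO[Si](CC)(CC)CC)([C@@H](O)C)C#CCC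
F7 | step 6 | (2E)-2-[(2S,4S)-4-ethyl-2-methyloctyl]but-2-en-1-ol | CCCC[C@H](CC)C[C@H](C)C/C(CO)=C\C
F8 | step 6 | [(2S,3S)-2-[(2S,4S)-4-ethyl-2-methyloctyl]-3-methyloxiran-2-yl]methanol | CCCC[C@H](CC)C[C@H](C)C[C@@]1(CO)O[C@H]1C
F9 | step 6 | (2R,3S)-2-[(2S,4S)-4-ethyl-2-methyloctyl]-3-methyloxirane-2-carbaldehyde | CCCC[C@H](CC)C[C@H](C)C[C@@]1(C=O)O[C@H]1C
F10 | step 6 | (2S,3S)-2-[(2S,4S)-4-ethyl-2-methyloctyl]-2-[(1Z)-2-iodobut-1-en-1-yl]-3-methyloxirane | CCCC[C@H](CC)C[C@H](C)C[C@@]1(/C=C(/CC)I)O[C@H]1C
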